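**Strategy**

The route rests on disconnecting ring A' across C1''–C2'' and C5''–C6''. Ring A' is hexasubstituted, with the lone methyl ether at C6'' wedged between C5''–CH3 and the C1'' methylene; a Danheiser benzannulation exploits exactly this pattern. Heating 3-ethoxy-2-methylcyclobutenone with a benzylic 1-methoxyalkyne builds ring A' in one operation and delivers methyl, methoxy, benzylic carbon and a free C2'' phenol in their final positions, leaving only C3'' open. The alkyne precursor carries ring A as a benzyl/MOM-protected phloroglucinol with a bromine atom at the future C4a, which tames the benzylic bromide used to make it and later anchors the flavonol.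

Key step: step 8

Remark: ring A carries a bromine atom at the future C4a as a spectator through the key step; 2-(benzyloxy)-N-methoxy-N-methylacetamide, 1-(benzyloxy)-4-(2-bromoethyl)benzene and LiNEt2 are taken as purchasable.

**Route**

Step 1
Reactants: 1 2,4,6-trihydroxybenzaldehyde
Product: 2 2,4-bis(benzyloxy)-6-hydroxybenzaldehyde
Conditions: BnBr (2.1 equiv), K2CO3, DMF, rt
Reagents that add atoms: benzyl bromide, BrCc1ccccc1
Why: Williamson ether synthesis in which the para hydroxyl and one ortho hydroxyl are alkylated while the remaining ortho hydroxyl, locked in a hydrogen bond to the formyl oxygen, stays free.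

Step 2
Reactants: 2 2,4-bis(benzyloxy)-6-hydroxybenzaldehyde
Product: 3 4,6-bis(benzyloxy)-3-bromo-2-hydroxybenzaldehyde
Conditions: NBS, i-Pr2NH (cat.), CH2Cl2, −20 → 0 °C
Reagents that add atoms: N-bromosuccinimide, O=C1CCC(=O)N1Br
Why: Electrophilic aromatic bromination (amine-catalysed ortho-bromination of a phenol with NBS) at C3, the carbon ortho to the chelated hydroxyl, which is the most nucleophilic site of 2-hydroxy-4,6-dialkoxyaryl carbonyl compounds and the one to which bromine is handed over from the phenol oxygen.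

Step 3
Reactants: 3 4,6-bis(benzyloxy)-3-bromo-2-hydroxybenzaldehyde
Product: 4 4,6-bis(benzyloxy)-3-bromo-2-(methoxymethoxy)benzaldehyde
Conditions: NaH, DMF, 0 °C; then MOMCl, 0 °C → rt
Reagents that add atoms: chloromethyl methyl ether, COCCl
Why: Williamson-type O-alkylation of the sodium phenoxide gives the MOM acetal, and the formyl group, having no α-hydrogen, tolerates NaH.

Step 4
Reactants: 4 4,6-bis(benzyloxy)-3-bromo-2-(methoxymethoxy)benzaldehyde
Product: 5 [4,6-bis(benzyloxy)-3-bromo-2-(methoxymethoxy)phenyl]methanol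
Conditions: NaBH4, THF/MeOH, 0 °C
Reagents that add atoms: none
Why: Hydride reduction of an aryl aldehyde by NaBH4, which leaves the aryl bromide and the acetal and benzyl ethers untouched.

Step 5
Reactants: 5 [4,6-bis(benzyloxy)-3-bromo-2-(methoxymethoxy)phenyl]methanol
Product: 7 1,5-bis(benzyloxy)-2-bromo-4-(bromomethyl)-3-(methoxymethoxy)benzene, via benzylic mesylate 6 (not isolated)
Conditions: MsCl, Et3N, CH2Cl2, −20 °C; then LiBr, THF, 0 °C; used crude at once
Reagents that add atoms: lithium bromide, [Li+].[Br-]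
Why: O-sulfonylation followed by Finkelstein-type SN2 displacement by bromide under non-acidic conditions that spare the MOM group; the electron-withdrawing ring bromine, which also twists its two alkoxy neighbours out of conjugation, slows ionisation of this trialkoxybenzyl bromide, which is still used at once without purification.

Step 6
Reactants: 7 1,5-bis(benzyloxy)-2-bromo-4-(bromomethyl)-3-(methoxymethoxy)benzene; 8 2-chloro-1,1-dimethoxyethane (chloroacetaldehyde dimethyl acetal)
Product: 10 1,5-bis(benzyloxy)-2-bromo-3-(methoxymethoxy)-4-(3-methoxyprop-2-yn-1-yl)benzene, via lithium methoxyacetylide 9 (not isolated)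
Conditions: 8 (2 equiv), LiNEt2 (3 equiv per 8), THF, 0 °C; then 7, DMPU, −78 → 0 °C
Reagents that add atoms: none
Why: SN2 alkylation of a lithium alkoxyacetylide, made from the chloroacetal by double elimination and deprotonation with LiNEt2, by a benzylic bromide in the presence of a dipolar cosolvent; the excess of the small, anionic acetylide at low temperature outruns the neutral diethylamine, and the aryl bromide does not exchange with an acetylide.

Step 7
Reactants: 11 1-ethoxyprop-1-yne; 12 acetyl chloride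
Product: 14 3-ethoxy-2-methylcyclobut-2-en-1-one, via ketene 13 (not isolated)
Conditions: Et3N, MeCN, 0 °C → rt
Reagents that add atoms: none
Why: Ketene–alkyne [2+2] cycloaddition in which ketene, made in the flask by dehydrochlorination of acetyl chloride, bonds through its carbonyl carbon to the methyl-bearing carbon of the ynol ether to give the 3-alkoxycyclobutenone.

Step 8
Reactants: 10 1,5-bis(benzyloxy)-2-bromo-3-(methoxymethoxy)-4-(3-methoxyprop-2-yn-1-yl)benzene; 14 3-ethoxy-2-methylcyclobut-2-en-1-one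
Product: 19 2-{[4,6-bis(benzyloxy)-3-bromo-2-(methoxymethoxy)phenyl]methyl}-5-ethoxy-3-methoxy-4-methylphenol, via vinylketene 15 (not isolated), via vinylcyclobutenone adduct 16 (not isolated), via dienylketene 17 (not isolated), via cyclohexadienone 18 (not isolated)
Conditions: 14 (1.5 equiv), PhMe, 110 °C, sealed tube; then KOH, MeOH, rt
Reagents that add atoms: none
Why: Thermal 4π electrocyclic opening of cyclobutenone 14 gives vinylketene 15, whose ketene C=C adds [2+2] to the electron-rich alkyne of 10 to give 4-vinylcyclobutenone 16; a second 4π opening gives dienylketene 17, which closes and tautomerises to phenol 19. The closest known reaction is the Danheiser benzannulation of cyclobutenones with alkoxyalkynes; a 3-alkoxycyclobutenone is an unusual partner, so temperature and stoichiometry are the variables to test. Ring A' is closed by thermal disrotatory 6π electrocyclisation of 17, which forms C2''–C3'' and gives cyclohexadienone 18 before enolisation. No stereocentre survives: the quaternary centre of 16 is racemic and is lost on ring opening. The step needs regioselectivity in the ketene–alkyne cycloaddition, secured by the methoxy group, which makes the remote alkyne carbon nucleophilic so that it bonds to the ketene carbonyl carbon (C1''–C2'') while the oxygen-bearing carbon bonds to the methyl-bearing ketene carbon (C5''–C6''), placing OMe between methyl and methylene. Chemoselectivity rests on the inertness of aryl bromide, MOM and benzyl ethers to heat, on a methyl ynol ether that cannot lose an alkene by retro-ene reaction, and on the closing KOH/MeOH treatment, which returns any product O-acylated by excess vinylketene.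

Step 9
Reactants: 19 2-{[4,6-bis(benzyloxy)-3-bromo-2-(methoxymethoxy)phenyl]methyl}-5-ethoxy-3-methoxy-4-methylphenol
Product: 20 1,5-bis(benzyloxy)-2-bromo-4-{[4-ethoxy-2-methoxy-6-(methoxymethoxy)-3-methylphenyl]methyl}-3-(methoxymethoxy)benzene
Conditions: MOMCl, i-Pr2NEt, CH2Cl2, 0 °C → rt
Reagents that add atoms: chloromethyl methyl ether, COCCl
Why: MOM acetal formation masks the phenol so that the organolithium and enolate steps need no sacrificial base and the phenoxide cannot be aroylated in step 11; the group leaves together with the ring A acetal in step 12.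

Step 10
Reactants: 20 1,5-bis(benzyloxy)-2-bromo-4-{[4-ethoxy-2-methoxy-6-(methoxymethoxy)-3-methylphenyl]methyl}-3-(methoxymethoxy)benzene; 21 2-(benzyloxy)-N-methoxy-N-methylacetamide
Product: 23 2-(benzyloxy)-1-[4,6-bis(benzyloxy)-3-{[4-ethoxy-2-methoxy-6-(methoxymethoxy)-3-methylphenyl]methyl}-2-(methoxymethoxy)phenyl]ethan-1-one, via aryllithium 22 (not isolated)
Conditions: n-BuLi (1.1 equiv), THF, −78 °C; then 21, −78 → 0 °C; H2O
Reagents that add atoms: none
Why: Bromine–lithium exchange at −78 °C is faster than any deprotonation of benzyl ethers or of C3''–H, and the aryllithium adds once to the Weinreb amide through a stable chelated tetrahedral adduct that releases the ketone only on work-up (Weinreb ketone synthesis).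

Step 11
Reactants: 23 2-(benzyloxy)-1-[4,6-bis(benzyloxy)-3-{[4-ethoxy-2-methoxy-6-(methoxymethoxy)-3-methylphenyl]methyl}-2-(methoxymethoxy)phenyl]ethan-1-one; 24 4-methoxybenzoyl chloride
Product: 26 2-(benzyloxy)-1-[4,6-bis(benzyloxy)-3-{[4-ethoxy-2-methoxy-6-(methoxymethoxy)-3-methylphenyl]methyl}-2-(methoxymethoxy)phenyl]-3-(4-methoxyphenyl)propane-1,3-dione (racemic), via lithium enolate 25 (not isolated)
Conditions: LiN(SiMe3)2 (2.2 equiv), THF, −78 °C; then 24, −78 → 0 °C; AcOH
Reagents that add atoms: none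
Why: Claisen-type C-acylation of the chelated lithium enolate of the α-alkoxy ketone by an aroyl chloride, run with a second equivalent of base because the 1,3-diketone formed is more acidic than the starting ketone; the new centre is racemic and is lost in step 12.

Step 12
Reactants: 26 2-(benzyloxy)-1-[4,6-bis(benzyloxy)-3-{[4-ethoxy-2-methoxy-6-(methoxymethoxy)-3-methylphenyl]methyl}-2-(methoxymethoxy)phenyl]-3-(4-methoxyphenyl)propane-1,3-dione
Product: 28 3,5,7-tris(benzyloxy)-8-[(4-ethoxy-6-hydroxy-2-methoxy-3-methylphenyl)methyl]-2-(4-methoxyphenyl)-4H-chromen-4-one, via hydroxy diketone 27 (not isolated)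
Conditions: HCl (cat.), MeOH/THF, 50 °C
Reagents that add atoms: none
Why: Acid methanolysis removes both MOM acetals, and the liberated O8a phenol adds to the anisoyl carbonyl and dehydrates (cyclodehydration of an o-hydroxyaryl 1,3-diketone, the second stage of a Baker–Venkataraman flavone synthesis); because O5 stays benzylated, only O8a can close the pyranone, which fixes the methylene at C8.

Step 13
Reactants: 28 3,5,7-tris(benzyloxy)-8-[(4-ethoxy-6-hydroxy-2-methoxy-3-methylphenyl)methyl]-2-(4-methoxyphenyl)-4H-chromen-4-one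
Product: 29 3-{[3,5,7-tris(benzyloxy)-2-(4-methoxyphenyl)-4-oxo-4H-chromen-8-yl]methyl}-6-ethoxy-2-hydroxy-4-methoxy-5-methylbenzaldehyde
Conditions: MgCl2, Et3N, (CH2O)n, THF, reflux; aq HCl work-up
Reagents that add atoms: paraformaldehyde (as formaldehyde), C=O
Why: Casnati–Skattebøl ortho-formylation, in which the magnesium phenoxide of the only free phenol delivers formaldehyde to its single open ortho position, C3'', under conditions that leave the flavone and the benzyl ethers alone.

Step 14
Reactants: 29 3-{[3,5,7-tris(benzyloxy)-2-(4-methoxyphenyl)-4-oxo-4H-chromen-8-yl]methyl}-6-ethoxy-2-hydroxy-4-methoxy-5-methylbenzaldehyde; 30 1-(benzyloxy)-4-(2-bromoethyl)benzene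
Product: 32 3,5,7-tris(benzyloxy)-8-({3-[3-(4-(benzyloxy)phenyl)-1-hydroxypropyl]-4-ethoxy-2-hydroxy-6-methoxy-5-methylphenyl}methyl)-2-(4-methoxyphenyl)-4H-chromen-4-one (racemic), via Grignard reagent 31 (not isolated)
Conditions: 30, Mg, THF; then 29 added to 31 (2.2 equiv), THF, −78 °C; H2O (pH 7)
Reagents that add atoms: none
Why: Grignard addition to an aldehyde, which at −78 °C is far more electrophilic than the doubly flanked vinylogous-ester carbonyl of the flavone; one equivalent of the reagent is spent on the phenol, and the new carbinol centre forms as a racemate that is erased by the oxidation in step 15.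

Step 15
Reactants: 32 3,5,7-tris(benzyloxy)-8-({3-[3-(4-(benzyloxy)phenyl)-1-hydroxypropyl]-4-ethoxy-2-hydroxy-6-methoxy-5-methylphenyl}methyl)-2-(4-methoxyphenyl)-4H-chromen-4-one
Product: 33 3,5,7-tris(benzyloxy)-8-({3-[3-(4-(benzyloxy)phenyl)propanoyl]-4-ethoxy-2-hydroxy-6-methoxy-5-methylphenyl}methyl)-2-(4-methoxyphenyl)-4H-chromen-4-one
Conditions: MnO2, CH2Cl2, rt
Reagents that add atoms: none
Why: MnO2 oxidation of the only alcohol present, an o-hydroxybenzylic one, to the aryl ketone, which is then stabilised by its hydrogen bond to O2''.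

Step 16
Reactants: 33 3,5,7-tris(benzyloxy)-8-({3-[3-(4-(benzyloxy)phenyl)propanoyl]-4-ethoxy-2-hydroxy-6-methoxy-5-methylphenyl}methyl)-2-(4-methoxyphenyl)-4H-chromen-4-one
Product: 34 4'''-hydroxytrianguletin, 8-({2,4-dihydroxy-3-[3-(4-hydroxyphenyl)propanoyl]-6-methoxy-5-methylphenyl}methyl)-3,5,7-trihydroxy-2-(4-methoxyphenyl)-4H-chromen-4-one
Conditions: BCl3, C6HMe5, CH2Cl2, −78 → 0 °C; MeOH, H2O
Reagents that add atoms: none
Why: Lewis-acid ether cleavage in which BCl3 removes the four benzyl groups at low temperature, pentamethylbenzene trapping the benzyl cations, and on warming splits the ethyl ether through its six-membered boron chelate to the C3'' ketone, whereas the methyl ethers at C4' and C6'' have no carbonyl neighbour and survive.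

**Compound list**

1 | 2,4,6-trihydroxybenzaldehyde | O=Cc1c(O)cc(O)cc1O | starting material
2 | 2,4-bis(benzyloxy)-6-hydroxybenzaldehyde | O=Cc1c(O)cc(OCc2ccccc2)cc1OCc1ccccc1 | intermediate
3 | 4,6-bis(benzyloxy)-3-bromo-2-hydroxybenzaldehyde | O=Cc1c(O)c(Br)c(OCc2ccccc2)cc1OCc1ccccc1 | intermediate
4 | 4,6-bis(benzyloxy)-3-bromo-2-(methoxymethoxy)benzaldehyde | O=Cc1c(OCOC)c(Br)c(OCc2ccccc2)cc1OCc1ccccc1 | intermediate
5 | [4,6-bis(benzyloxy)-3-bromo-2-(methoxymethoxy)phenyl]methanol | OCc1c(OCOC)c(Br)c(OCc2ccccc2)cc1OCc1ccccc1 | intermediate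
6 | [4,6-bis(benzyloxy)-3-bromo-2-(methoxymethoxy)phenyl]methyl methanesulfonate | CS(=O)(=O)OCc1c(OCOC)c(Br)c(OCc2ccccc2)cc1OCc1ccccc1 | intermediate
7 | 1,5-bis(benzyloxy)-2-bromo-4-(bromomethyl)-3-(methoxymethoxy)benzene | BrCc1c(OCOC)c(Br)c(OCc2ccccc2)cc1OCc1ccccc1 | intermediate
8 | 2-chloro-1,1-dimethoxyethane | COC(CCl)OC | starting material
9 | lithium methoxyacetylide | [Li]C#COC | intermediate
10 | 1,5-bis(benzyloxy)-2-bromo-3-(methoxymethoxy)-4-(3-methoxyprop-2-yn-1-yl)benzene | COC#CCc1c(OCOC)c(Br)c(OCc2ccccc2)cc1OCc1ccccc1 | intermediate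
11 | 1-ethoxyprop-1-yne | CCOC#CC | starting material
12 | acetyl chloride | CC(Cl)=O | starting material
13 | ketene | C=C=O | intermediate
14 | 3-ethoxy-2-methylcyclobut-2-en-1-one | CCOC1=C(C)C(=O)C1 | intermediate
15 | 3-ethoxy-2-methylbuta-1,3-dien-1-one (vinylketene) | CCOC(=C)C(C)=C=O | intermediate
16 | 2-{[4,6-bis(benzyloxy)-3-bromo-2-(methoxymethoxy)phenyl]methyl}-4-(1-ethoxyethenyl)-3-methoxy-4-methylcyclobut-2-en-1-one (racemic) | CCOC(=C)C1(C)C(OC)=C(Cc2c(OCOC)c(Br)c(OCc3ccccc3)cc2OCc2ccccc2)C1=O | intermediate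
17 | (3E)-2-{[4,6-bis(benzyloxy)-3-bromo-2-(methoxymethoxy)phenyl]methyl}-5-ethoxy-3-methoxy-4-methylhexa-1,3,5-trien-1-one (dienylketene, ketene carbon and ethoxyvinyl group cis) | O=C=C(Cc1c(OCOC)c(Br)c(OCc2ccccc2)cc1OCc1ccccc1)/C(OC)=C(\C(OCC)=C)C | intermediate
18 | 2-{[4,6-bis(benzyloxy)-3-bromo-2-(methoxymethoxy)phenyl]methyl}-5-ethoxy-3-methoxy-4-methylcyclohexa-2,4-dien-1-one | CCOC1=C(C)C(OC)=C(Cc2c(OCOC)c(Br)c(OCc3ccccc3)cc2OCc2ccccc2)C(=O)C1 | intermediate
19 | 2-{[4,6-bis(benzyloxy)-3-bromo-2-(methoxymethoxy)phenyl]methyl}-5-ethoxy-3-methoxy-4-methylphenol | CCOc1cc(O)c(Cc2c(OCOC)c(Br)c(OCc3ccccc3)cc2OCc2ccccc2)c(OC)c1C | intermediate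
20 | 1,5-bis(benzyloxy)-2-bromo-4-{[4-ethoxy-2-methoxy-6-(methoxymethoxy)-3-methylphenyl]methyl}-3-(methoxymethoxy)benzene | CCOc1cc(OCOC)c(Cc2c(OCOC)c(Br)c(OCc3ccccc3)cc2OCc2ccccc2)c(OC)c1C | intermediate
21 | 2-(benzyloxy)-N-methoxy-N-methylacetamide | CON(C)C(=O)COCc1ccccc1 | starting material
22 | {4,6-bis(benzyloxy)-3-{[4-ethoxy-2-methoxy-6-(methoxymethoxy)-3-methylphenyl]methyl}-2-(methoxymethoxy)phenyl}lithium | CCOc1cc(OCOC)c(Cc2c(OCOC)c([Li])c(OCc3ccccc3)cc2OCc2ccccc2)c(OC)c1C | intermediate
23 | 2-(benzyloxy)-1-[4,6-bis(benzyloxy)-3-{[4-ethoxy-2-methoxy-6-(methoxymethoxy)-3-methylphenyl]methyl}-2-(methoxymethoxy)phenyl]ethan-1-one | CCOc1cc(OCOC)c(Cc2c(OCOC)c(C(=O)COCc3ccccc3)c(OCc3ccccc3)cc2OCc2ccccc2)c(OC)c1C | intermediate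
24 | 4-methoxybenzoyl chloride | COc1ccc(C(Cl)=O)cc1 | starting material
25 | lithium (Z)-enolate of 23 (O–Li and benzyloxy cis) | CCOc1cc(OCOC)c(Cc2c(OCOC)c(/C(O[Li])=C/OCc3ccccc3)c(OCc3ccccc3)cc2OCc2ccccc2)c(OC)c1C | intermediate
26 | 2-(benzyloxy)-1-[4,6-bis(benzyloxy)-3-{[4-ethoxy-2-methoxy-6-(methoxymethoxy)-3-methylphenyl]methyl}-2-(methoxymethoxy)phenyl]-3-(4-methoxyphenyl)propane-1,3-dione (racemic) | CCOc1cc(OCOC)c(Cc2c(OCOC)c(C(=O)C(OCc3ccccc3)C(=O)c3ccc(OC)cc3)c(OCc3ccccc3)cc2OCc2ccccc2)c(OC)c1C | intermediate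
27 | 2-(benzyloxy)-1-{4,6-bis(benzyloxy)-3-[(4-ethoxy-6-hydroxy-2-methoxy-3-methylphenyl)methyl]-2-hydroxyphenyl}-3-(4-methoxyphenyl)propane-1,3-dione (racemic) | CCOc1cc(O)c(Cc2c(O)c(C(=O)C(OCc3ccccc3)C(=O)c3ccc(OC)cc3)c(OCc3ccccc3)cc2OCc2ccccc2)c(OC)c1C | intermediate
28 | 3,5,7-tris(benzyloxy)-8-[(4-ethoxy-6-hydroxy-2-methoxy-3-methylphenyl)methyl]-2-(4-methoxyphenyl)-4H-chromen-4-one | COc1ccc(-c2oc3c(Cc4c(O)cc(OCC)c(C)c4OC)c(OCc4ccccc4)cc(OCc4ccccc4)c3c(=O)c2OCc2ccccc2)cc1 | intermediate
29 | 3-{[3,5,7-tris(benzyloxy)-2-(4-methoxyphenyl)-4-oxo-4H-chromen-8-yl]methyl}-6-ethoxy-2-hydroxy-4-methoxy-5-methylbenzaldehyde | COc1ccc(-c2oc3c(Cc4c(O)c(C=O)c(OCC)c(C)c4OC)c(OCc4ccccc4)cc(OCc4ccccc4)c3c(=O)c2OCc2ccccc2)cc1 | intermediate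
30 | 1-(benzyloxy)-4-(2-bromoethyl)benzene | BrCCc1ccc(OCc2ccccc2)cc1 | starting material
31 | {2-[4-(benzyloxy)phenyl]ethyl}magnesium bromide | Br[Mg]CCc1ccc(OCc2ccccc2)cc1 | intermediate
32 | 3,5,7-tris(benzyloxy)-8-({3-[3-(4-(benzyloxy)phenyl)-1-hydroxypropyl]-4-ethoxy-2-hydroxy-6-methoxy-5-methylphenyl}methyl)-2-(4-methoxyphenyl)-4H-chromen-4-one (racemic) | COc1ccc(-c2oc3c(Cc4c(O)c(C(O)CCc5ccc(OCc6ccccc6)cc5)c(OCC)c(C)c4OC)c(OCc4ccccc4)cc(OCc4ccccc4)c3c(=O)c2OCc2ccccc2)cc1 | intermediate
33 | 3,5,7-tris(benzyloxy)-8-({3-[3-(4-(benzyloxy)phenyl)propanoyl]-4-ethoxy-2-hydroxy-6-methoxy-5-methylphenyl}methyl)-2-(4-methoxyphenyl)-4H-chromen-4-one | COc1ccc(-c2oc3c(Cc4c(O)c(C(=O)CCc5ccc(OCc6ccccc6)cc5)c(OCC)c(C)c4OC)c(OCc4ccccc4)cc(OCc4ccccc4)c3c(=O)c2OCc2ccccc2)cc1 | intermediate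
34 | 4'''-hydroxytrianguletin (no stereocentre) | COc1ccc(-c2oc3c(Cc4c(O)c(C(=O)CCc5ccc(O)cc5)c(O)c(C)c4OC)c(O)cc(O)c3c(=O)c2O)cc1 | target

**Step count and risks**

Total step count: 16. Longest linear sequence: 15 steps (steps 1–6 and 8–16, from 2,4,6-trihydroxybenzaldehyde).

The three steps most likely to fail:

1. Step 8. The vinylogous-ester cyclobutenone 14 may resist electrocyclic opening until temperatures at which alkyne 10 isomerises or polymerises, so that vinylketene 15 is never present beside intact 10. The fallback makes 15 at room temperature by photochemical Wolff rearrangement, the second-generation form of the same benzannulation. Ethyl vinyl ether is lithiated with t-BuLi to (1-ethoxyvinyl)lithium F1, which is acylated with N-methoxy-N-methylpropanamide to 2-ethoxypent-1-en-3-one F2. The lithium enolate of F2 is trifluoroacetylated with 2,2,2-trifluoroethyl trifluoroacetate to racemic 2-ethoxy-6,6,6-trifluoro-4-methylhex-1-ene-3,5-dione F3, and detrifluoroacetylative diazo transfer with methanesulfonyl azide and Et3N should give 2-diazo-4-ethoxypent-4-en-3-one F4. Irradiation of F4 at 365 nm in the presence of 10, a wavelength at which the aryl bromide and the benzyl ethers are transparent, should give 15 and then 16, and warming to 80 °C should carry 16 through 17 and 18 to phenol 19. The fallback sets out from 10 and returns to the route at 19.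

2. Step 6. The liberated diethylamine may be N-alkylated by the reactive benzylic bromide, and the doubly activated CH2 of 10 may isomerise from propargyl to allene under the strongly basic conditions. In the fallback, acetylide 9 is quenched with Bu3SnCl and distilled to tributyl(methoxyethynyl)stannane F5, which is coupled with bromide 7 under neutral conditions by Stille coupling (Pd(PPh3)4, THF, 50 °C). The fallback sets out from 7 and 9 and returns to the route at 10.

3. Step 14. The Grignard reagent may also attack the flavone carbonyl or C2, and the o-hydroxybenzylic carbinol may ionise to an o-quinone methide on work-up. In the fallback, phenol 28 is esterified with 3-[4-(benzyloxy)phenyl]propanoic acid (DCC, DMAP, Steglich esterification) to the aryl ester 2-{[3,5,7-tris(benzyloxy)-2-(4-methoxyphenyl)-4-oxo-4H-chromen-8-yl]methyl}-5-ethoxy-3-methoxy-4-methylphenyl 3-[4-(benzyloxy)phenyl]propanoate F6. A Fries rearrangement promoted by ZrCl4 in CH2Cl2 at room temperature should then move the acyl group to C3'', the only free ortho position, the para position being blocked by the methyl group. The fallback sets out from 28 and returns to the route at 33, bypassing steps 13–15.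

**Further compounds**

F1 | step 8 | (1-ethoxyvinyl)lithium | [Li]C(=C)OCC
F2 | step 8 | 2-ethoxypent-1-en-3-one | CCOC(=C)C(=O)CC
F3 | step 8 | 2-ethoxy-6,6,6-trifluoro-4-methylhex-1-ene-3,5-dione (racemic) | CCOC(=C)C(=O)C(C)C(=O)C(F)(F)F
F4 | step 8 | 2-diazo-4-ethoxypent-4-en-3-one | CCOC(=C)C(=O)C(C)=[N+]=[N-]
F5 | step 6 | tributyl(methoxyethynyl)stannane | CCCC[Sn](CCCC)(CCCC)C#COC
F6 | step 14 | 2-{[3,5,7-tris(benzyloxy)-2-(4-methoxyphenyl)-4-oxo-4H-chromen-8-yl]methyl}-5-ethoxy-3-methoxy-4-methylphenyl 3-[4-(benzyloxy)phenyl]propanoate | COc1ccc(-c2oc3c(Cc4c(OC(=O)CCc5ccc(OCc6ccccc6)cc5)cc(OCC)c(C)c4OC)c(OCc4ccccc4)cc(OCc4ccccc4)c3c(=O)c2OCc2ccccc2)cc1
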